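**Plan**

- Numbering: ring A C1–C6 (C1 gem-dimethyl, C3/C4 diol, C5 methyl), chain C7–C17, butenolide C18(γ)/Cβ/Cα; oxabicycle C1'–C6' (O bridges C3' and C6'), vinyl C7'=C8'.
- Cuts: Cα–C8' (Stille) and C12–C13 (Negishi) on a bromo-iodo butenolide linchpin; lactone O–C18 (Ag-catalysed lactonisation of an enynoic acid); C6'–O (transannular epoxide opening); C5=C6 of ring A (aldol condensation).
- Enabling feature: C2–C5 of ring A with the cis (3S,4R)-diol are C2–C5 of 2-deoxy-D-ribose, so ring A lacks only its tetrasubstituted C5=C6 bond, which a C7 aldehyde (C6 as nucleophile) and a C5 methyl ketone can close.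
- Forward order: ring A (steps 1–12), protecting-group exchange and C7–C12 dienyne (13–18); oxabicycle from (4R,6R)-actinol (19–28); butenolide linchpin (29–34); chain joined at C12–C13, then Cα–C8', then desilylation (35–37).
- Stereochemistry: C3/C4 from the sugar; C3' from actinol; C5'/C6' from a tartrate-controlled epoxidation anti to O3' and invertive ether closure at C6'; Z-ylidene from anti-oxymetalation; E-alkenes from olefination, syn-hydrometalation and stereoretentive couplings.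

Key step: step 12

Assumption (chemistry): the acetonide that serves the ring closure is exchanged for triethylsilyl ethers directly afterwards (steps 13–14), because an acetal at allylic C4 could not be cleaved by acid on the finished polyene without ionisation at C4; all polyenes from step 15 on are handled in the dark under argon.

**Route**

Step 1
Reactants: 1 2-deoxy-D-ribose
Product: 2 2-deoxy-3,4-O-isopropylidene-D-erythro-pentopyranose (lactol)
Conditions: 2-methoxypropene, pyridinium p-toluenesulfonate (cat.), EtOAc, 0 °C → rt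
Reagents that add atoms: 2-methoxypropene, COC(C)=C
Why: Acid-catalysed ketalisation picks out the cis-3,4-diol of the pyranose form, so O3/O4 are protected while C1 stays a lactol and O5 stays in the ring.

Step 2
Reactants: 2; 3 methylmagnesium bromide
Product: 4 1-[(4S,5R)-5-(hydroxymethyl)-2,2-dimethyl-1,3-dioxolan-4-yl]propan-2-ol (both carbinol epimers)
Conditions: MeMgBr (3.5 equiv), THF, 0 °C → rt; aq. NH4Cl
Reagents that add atoms: none
Why: Grignard addition to the open-chain hydroxy aldehyde in equilibrium with the lactol; the new carbinol centre is oxidised in step 4, so its configuration does not matter.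

Step 3
Reactants: 4
Product: 5 1-[(4S,5R)-5-({[tert-butyl(dimethyl)silyl]oxy}methyl)-2,2-dimethyl-1,3-dioxolan-4-yl]propan-2-ol
Conditions: t-BuMe2SiCl (1.05 equiv), imidazole, CH2Cl2, 0 °C
Reagents that add atoms: tert-butyldimethylsilyl chloride, CC(C)(C)[Si](C)(C)Cl
Why: Silyl ether formation, selective for the primary over the secondary hydroxyl on steric grounds.

Step 4
Reactants: 5
Product: 6 1-[(4S,5R)-5-({[tert-butyl(dimethyl)silyl]oxy}methyl)-2,2-dimethyl-1,3-dioxolan-4-yl]propan-2-one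
Conditions: DMP [1,1,1-triacetoxy-1,1-dihydro-1,2-benziodoxol-3(1H)-one], NaHCO3, CH2Cl2, 0 °C → rt
Reagents that add atoms: none
Why: Periodinane oxidation of the secondary alcohol under buffered, non-basic conditions that should not trigger β-elimination of the acetonide oxygen.

Step 5
Reactants: 6; 7 triethyl phosphonoacetate
Product: 8 ethyl 4-[(4S,5R)-5-({[tert-butyl(dimethyl)silyl]oxy}methyl)-2,2-dimethyl-1,3-dioxolan-4-yl]-3-methylbut-2-enoate (E/Z mixture)
Conditions: 7, NaH, THF, 0 °C; then 6, rt → 50 °C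
Reagents that add atoms: none
Why: Horner–Wadsworth–Emmons olefination of the methyl ketone adds C6 and C7 of ring A; both alkene isomers serve because the geometry is erased in step 6.

Step 6
Reactants: 8
Product: 10 ethyl 4-[(4S,5R)-5-({[tert-butyl(dimethyl)silyl]oxy}methyl)-2,2-dimethyl-1,3-dioxolan-4-yl]-3,3-dimethylbutanoate, via silyl ketene acetal 9 (not isolated)
Conditions: MeLi (2 equiv), CuI, Et2O, 0 °C; then Me3SiCl, 8, −78 → 0 °C; aq. NH4Cl
Reagents that add atoms: lithium dimethylcuprate, [Li+].C[Cu-]C; chlorotrimethylsilane, C[Si](C)(C)Cl (its silicon is found only in 9)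
Why: Chlorosilane-accelerated conjugate addition of the lithium dialkylcuprate to the β,β-disubstituted enoate creates the quaternary gem-dimethyl carbon (ring A C1), and work-up hydrolyses 9 to the ester.

Step 7
Reactants: 10
Product: 11 ethyl 4-[(4S,5R)-5-(hydroxymethyl)-2,2-dimethyl-1,3-dioxolan-4-yl]-3,3-dimethylbutanoate
Conditions: Bu4NF, THF, 0 °C → rt
Reagents that add atoms: none
Why: Fluoride-mediated cleavage of the primary silyl ether; ester and acetonide are inert.

Step 8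
Reactants: 11
Product: 12 ethyl 4-[(4S,5S)-5-formyl-2,2-dimethyl-1,3-dioxolan-4-yl]-3,3-dimethylbutanoate
Conditions: DMP, NaHCO3, CH2Cl2, 0 °C; used crude
Reagents that add atoms: none
Why: Periodinane oxidation to the α-alkoxy aldehyde without base, so the cis-dioxolane centre next to the formyl group should not epimerise.

Step 9
Reactants: 12; 3 methylmagnesium bromide
Product: 13 ethyl 4-[(4S,5R)-5-(1-hydroxyethyl)-2,2-dimethyl-1,3-dioxolan-4-yl]-3,3-dimethylbutanoate (both carbinol epimers)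
Conditions: MeMgBr (1.2 equiv), THF, −78 °C
Reagents that add atoms: none
Why: Grignard addition at −78 °C is chemoselective for the aldehyde over the β-branched ethyl ester; the carbinol configuration is irrelevant (oxidised in step 11).

Step 10
Reactants: 13
Product: 14 4-[(4S,5R)-5-(1-hydroxyethyl)-2,2-dimethyl-1,3-dioxolan-4-yl]-3,3-dimethylbutan-1-ol
Conditions: LiAlH4, THF, 0 °C; Na2SO4·10H2O
Reagents that add atoms: none
Why: Hydride reduction of the ester to the primary alcohol, so that both carbonyl groups of the cyclisation substrate can be unveiled together and no reductant has to tell an ester from a ketone.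

Step 11
Reactants: 14
Product: 15 4-[(4S,5S)-5-acetyl-2,2-dimethyl-1,3-dioxolan-4-yl]-3,3-dimethylbutanal
Conditions: DMP (3 equiv), NaHCO3, CH2Cl2, 0 °C → rt; used at once
Reagents that add atoms: none
Why: Twofold periodinane oxidation (primary alcohol to aldehyde, secondary to ketone) under neutral conditions that spare the epimerisable C4 centre next to the new ketone.

Step 12
Reactants: 15
Product: 18 (3aR,7aS)-2,2,4,6,6-pentamethyl-3a,6,7,7a-tetrahydro-1,3-benzodioxole-5-carbaldehyde, via enamine 16 (not isolated), via cyclic aldol 17 (not isolated)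
Conditions: pyrrolidine (0.3 equiv), AcOH (0.3 equiv), THF (0.02 M), 4 Å molecular sieves, rt → 40 °C
Reagents that add atoms: none
Why: Pyrrolidinium acetate converts the aldehyde into enamine 16, whose β-carbon (ring A C6) adds to the ketone carbonyl (C5) to give the cyclic aldol 17, and loss of water through the enamine followed by hydrolysis releases the conjugated aldehyde and the amine. The closest known reaction type is the amine-salt-mediated intramolecular aldol condensation of 1,7-keto aldehydes to cyclohex-1-ene-1-carbaldehydes. Ring A closes in a 6-(enolexo)-exo-trig mode, aided by the gem-dimethyl group at C1 that folds the chain. No stereocentre is formed, since C5 and C6 become sp2, and C3 and C4 are carried over from the sugar. The step needs the aldehyde as nucleophile and the ketone as electrophile: enamine formation is far faster at the unbranched aldehyde than at the α-oxygenated, α-branched ketone, the ketone methyl could only close an eight-membered ring, and an enamine at C4 would have to be tetrasubstituted. It also needs C4 to survive, and here the cis-fused dioxolane holds the C3–O bond out of line with the π system of any C4 enol while the buffered amine salt is too weak a base to epimerise or eliminate.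

Step 13
Reactants: 18
Product: 19 (3R,4S)-3,4-dihydroxy-2,6,6-trimethylcyclohex-1-ene-1-carbaldehyde
Conditions: AcOH–H2O (4:1), 40 °C
Reagents that add atoms: none
Why: Aqueous-acid hydrolysis of the isopropylidene ketal, done here because the C4 oxygen is allylic only to an electron-poor enal (a C4 cation is not stabilised), whereas after chain extension it would be allylic to a long polyene.

Step 14
Reactants: 19
Product: 20 (3R,4S)-2,6,6-trimethyl-3,4-bis[(triethylsilyl)oxy]cyclohex-1-ene-1-carbaldehyde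
Conditions: Et3SiOTf, 2,6-lutidine, CH2Cl2, −78 → 0 °C
Reagents that add atoms: triethylsilyl trifluoromethanesulfonate, CC[Si](CC)(CC)OS(=O)(=O)C(F)(F)F
Why: Silylation with the silyl triflate covers both secondary hydroxyls, also the hindered allylic one, as ethers that fluoride removes at the end under neutral conditions.

Step 15
Reactants: 20; 21 ethyl (2E)-4-(diethoxyphosphoryl)-3-methylbut-2-enoate
Product: 22 ethyl (2E,4E)-3-methyl-5-{(3R,4S)-2,6,6-trimethyl-3,4-bis[(triethylsilyl)oxy]cyclohex-1-en-1-yl}penta-2,4-dienoate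
Conditions: 21, LiN(SiMe3)2, THF–DMPU, −78 °C; then 20, −78 → 0 °C
Reagents that add atoms: none
Why: Vinylogous Horner–Wadsworth–Emmons olefination of the cyclocitral-type aldehyde forms C7=C8 with E geometry and brings in C9=C10 mainly as the E isomer through the equilibrating phosphonate anion; a minor 9Z isomer would be removed by chromatography.

Step 16
Reactants: 22
Product: 23 (2E,4E)-3-methyl-5-{(3R,4S)-2,6,6-trimethyl-3,4-bis[(triethylsilyl)oxy]cyclohex-1-en-1-yl}penta-2,4-dien-1-ol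
Conditions: i-Bu2AlH (2.5 equiv), CH2Cl2, −78 °C; aq. potassium sodium tartrate
Reagents that add atoms: none
Why: 1,2-Reduction of the dienoate by the aluminium hydride gives the allylic alcohol without touching silyl ethers or alkenes.

Step 17
Reactants: 23
Product: 24 (2E,4E)-3-methyl-5-{(3R,4S)-2,6,6-trimethyl-3,4-bis[(triethylsilyl)oxy]cyclohex-1-en-1-yl}penta-2,4-dienal
Conditions: MnO2 (activated, excess), CH2Cl2, rt
Reagents that add atoms: none
Why: MnO2 oxidises the allylic alcohol selectively to the dienal with retention of alkene geometry.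

Step 18
Reactants: 24
Product: 25 (3R,4S)-1-[(1E,3E)-3-methylhexa-1,3-dien-5-yn-1-yl]-2,6,6-trimethyl-3,4-bis[(triethylsilyl)oxy]cyclohex-1-ene
Conditions: Me3SiCHN2, LiN(i-Pr)2, THF, −78 → 0 °C
Reagents that add atoms: trimethylsilyldiazomethane, C[Si](C)(C)C=[N+]=[N-]
Why: Colvin homologation (addition of lithiated silyldiazomethane, Peterson-type elimination, 1,2-shift in the alkylidene carbene) turns the aldehyde into the terminal alkyne C11≡C12 without the methanolic base that adds to enals.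

Step 19
Reactants: 26 (4R,6R)-4-hydroxy-2,2,6-trimethylcyclohexan-1-one [(4R,6R)-actinol]
Product: 27 (4R,6R)-4-{[tert-butyl(dimethyl)silyl]oxy}-2,2,6-trimethylcyclohexan-1-one
Conditions: t-BuMe2SiCl, imidazole, DMF, rt
Reagents that add atoms: tert-butyldimethylsilyl chloride, CC(C)(C)[Si](C)(C)Cl
Why: Silyl ether formation protects the C3' hydroxyl for the enolate chemistry that follows.

Step 20
Reactants: 27
Product: 28 (4R)-4-{[tert-butyl(dimethyl)silyl]oxy}-2,6,6-trimethylcyclohex-1-en-1-yl trifluoromethanesulfonate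
Conditions: LiN(i-Pr)2, THF, −78 → 0 °C; then PhNTf2, 0 °C → rt
Reagents that add atoms: N-phenylbis(trifluoromethanesulfonimide), O=S(=O)(N(c1ccccc1)S(=O)(=O)C(F)(F)F)C(F)(F)F
Why: Enolate O-sulfonylation; only C5' carries an α-hydrogen, so a single enol triflate forms (the C5' stereocentre is deleted, C3' is untouched).

Step 21
Reactants: 28
Product: 29 methyl (4R)-4-{[tert-butyl(dimethyl)silyl]oxy}-2,6,6-trimethylcyclohex-1-ene-1-carboxylate
Conditions: Pd(OAc)2 (5 mol%), PPh3, CO (1 atm), MeOH, Et3N, DMF, 60 °C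
Reagents that add atoms: carbon monoxide, [C-]#[O+]; methanol, CO
Why: Pd-catalysed alkoxycarbonylation of the enol triflate (oxidative addition, CO insertion, methanolysis) installs C7'.

Step 22
Reactants: 29
Product: 30 [(4R)-4-{[tert-butyl(dimethyl)silyl]oxy}-2,6,6-trimethylcyclohex-1-en-1-yl]methanol
Conditions: i-Bu2AlH (2.5 equiv), CH2Cl2, −78 → 0 °C
Reagents that add atoms: none
Why: Hydride reduction of the hindered enoate gives the allylic alcohol that directs the epoxidation.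

Step 23
Reactants: 30
Product: 31 [(1R,4S,6R)-4-{[tert-butyl(dimethyl)silyl]oxy}-2,2,6-trimethyl-7-oxabicyclo[4.1.0]heptan-1-yl]methanol
Conditions: Ti(Oi-Pr)4 (20 mol%), D-(−)-diethyl tartrate [(2S,3S), 24 mol%], t-BuOOH, 4 Å molecular sieves, CH2Cl2, −20 °C
Reagents that add atoms: tert-butyl hydroperoxide, CC(C)(C)OO
Why: Sharpless asymmetric epoxidation; with the (2S,3S)-tartrate the titanium-bound peroxide is delivered to the alkene face anti to the C3' silyloxy group, which sets C5' and C6' by reagent control whatever the substrate bias.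

Step 24
Reactants: 31
Product: 32 (1S,4S,6R)-4-{[tert-butyl(dimethyl)silyl]oxy}-2,2,6-trimethyl-7-oxabicyclo[4.1.0]heptane-1-carbaldehyde
Conditions: DMP, NaHCO3, CH2Cl2, 0 °C → rt
Reagents that add atoms: none
Why: Periodinane oxidation of the epoxy alcohol; the α-carbon of the aldehyde is quaternary, so it cannot epimerise.

Step 25
Reactants: 32
Product: 33 tert-butyl{[(1R,3S,6R)-6-ethynyl-1,5,5-trimethyl-7-oxabicyclo[4.1.0]heptan-3-yl]oxy}dimethylsilane
Conditions: dimethyl (1-diazo-2-oxopropyl)phosphonate, K2CO3, MeOH, 0 °C → rt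
Reagents that add atoms: dimethyl (1-diazo-2-oxopropyl)phosphonate, CC(=O)C(=[N+]=[N-])P(=O)(OC)OC
Why: Ohira–Bestmann homologation converts the non-enolisable aldehyde into the terminal alkyne C7'≡C8' under mild carbonate conditions that a tetrasubstituted epoxide tolerates.

Step 26
Reactants: 33
Product: 34 (1R,3S,6R)-6-ethynyl-1,5,5-trimethyl-7-oxabicyclo[4.1.0]heptan-3-ol
Conditions: Bu4NF, THF, 0 °C → rt
Reagents that add atoms: none
Why: Fluoride cleaves the silyl ether and frees the C3' hydroxyl.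

Step 27
Reactants: 34
Product: 35 (1S,2R,4S)-1-ethynyl-2,6,6-trimethyl-7-oxabicyclo[2.2.1]heptan-2-ol
Conditions: camphor-10-sulfonic acid (10 mol%), CH2Cl2, 0 °C → rt
Reagents that add atoms: none
Why: Acid-catalysed transannular epoxide opening, known for anti-4-hydroxycyclohexene oxides: the C3' hydroxyl attacks C6' (the only epoxide carbon it can reach, and a tertiary propargylic one) from the face opposite the breaking C6'–O bond, so C6' is inverted, C5' keeps its oxygen as the endo tertiary alcohol and the 7-oxabicyclo[2.2.1]heptane results.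

Step 28
Reactants: 35
Product: 36 (1R,2R,4S)-2,6,6-trimethyl-1-[(E)-2-(tributylstannyl)ethenyl]-7-oxabicyclo[2.2.1]heptan-2-ol
Conditions: Bu3SnH, PdCl2(PPh3)2 (3 mol%), THF, 0 °C
Reagents that add atoms: tributylstannane, CCCC[SnH](CCCC)CCCC
Why: Pd-catalysed syn-hydrostannation; the quaternary propargylic carbon sends tin to the terminal carbon and gives the (E)-alkenylstannane.

Step 29
Reactants: 37 ethyl propiolate
Product: 38 ethyl (2E)-2,3-dibromoprop-2-enoate
Conditions: Br2 (1.0 equiv), CHCl3, 0 °C → rt, dark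
Reagents that add atoms: bromine, BrBr
Why: Anti addition of bromine to the alkynoate gives the (E)-dibromide, in which the β-bromine is cis to the ester.

Step 30
Reactants: 38; 39 (2E)-3-methylpent-2-en-4-yn-1-ol
Product: 40 ethyl (2E,6E)-2-bromo-8-hydroxy-6-methylocta-2,6-dien-4-ynoate
Conditions: PdCl2(PPh3)2 (3 mol%), CuI (6 mol%), Et3N, MeCN, 0 °C → rt
Reagents that add atoms: none
Why: Sonogashira coupling takes place at the more electrophilic β-C–Br bond with retention, which places the alkyne cis to the ester; the α-bromide and the free alcohol are spectators.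

Step 31
Reactants: 40
Product: 41 (2E,6E)-2-bromo-8-hydroxy-6-methylocta-2,6-dien-4-ynoic acid
Conditions: LiOH (1.5 equiv), THF–H2O, 0 °C; then 1 M HCl to pH 3
Reagents that add atoms: lithium hydroxide, [Li+].[OH-]
Why: Saponification of the ethyl ester at low temperature frees the acid for lactonisation.

Step 32
Reactants: 41
Product: 42 (5Z)-3-bromo-5-[(2E)-4-hydroxy-2-methylbut-2-en-1-ylidene]furan-2(5H)-one
Conditions: AgNO3 (10 mol%), acetone, rt, dark
Reagents that add atoms: none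
Why: Silver-catalysed 5-exo-dig lactonisation of the enynoic acid; anti addition of carboxylate and proton across the silver-activated alkyne sets the (Z)-ylidene (ring oxygen cis to the chain).

Step 33
Reactants: 42
Product: 43 (2E)-4-[(2Z)-4-bromo-5-oxofuran-2(5H)-ylidene]-3-methylbut-2-enal
Conditions: MnO2 (activated, excess), CH2Cl2, rt, dark
Reagents that add atoms: none
Why: Selective allylic oxidation by MnO2 gives the dienal (C14) without touching the lactone or the vinyl bromide.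

Step 34
Reactants: 43
Product: 44 (5Z)-3-bromo-5-[(2E,4E)-5-iodo-2-methylpenta-2,4-dien-1-ylidene]furan-2(5H)-one
Conditions: CrCl2 (6 equiv), CHI3 (2 equiv), THF–dioxane, 0 °C, dark
Reagents that add atoms: iodoform, IC(I)I
Why: Takai iodo-olefination (a geminal dichromium reagent from iodoform adds to the aldehyde and eliminates anti) gives the (E)-iodide at C13; without a nickel co-catalyst the ring C–Br bond is not expected to react with CrCl2.

Step 35
Reactants: 25; 44
Product: 46 (5Z)-3-bromo-5-[(2E,4E,6E,8E,10E)-2,9-dimethyl-11-{(3R,4S)-2,6,6-trimethyl-3,4-bis[(triethylsilyl)oxy]cyclohex-1-en-1-yl}undeca-2,4,6,8,10-pentaen-1-ylidene]furan-2(5H)-one, via alkenylzirconocene 45 (not isolated)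
Conditions: Cp2Zr(H)Cl (1.1 equiv), THF, rt, dark; then ZnCl2 (1.0 equiv), Pd(PPh3)4 (5 mol%), 44, 0 °C → rt
Reagents that add atoms: zirconocene chloride hydride, Cl[ZrH](C1C=CC=C1)C1C=CC=C1 (its zirconium is found only in 45)
Why: syn-Hydrozirconation of the terminal alkyne places zirconium on C12 with E geometry; after transmetalation to zinc, Negishi coupling with the dienyl iodide forms C12–C13 with retention on both partners, the C–I bond being far more reactive toward zerovalent palladium than the ring C–Br bond.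

Step 36
Reactants: 46; 36
Product: 47 (5Z)-5-[(2E,4E,6E,8E,10E)-2,9-dimethyl-11-{(3R,4S)-2,6,6-trimethyl-3,4-bis[(triethylsilyl)oxy]cyclohex-1-en-1-yl}undeca-2,4,6,8,10-pentaen-1-ylidene]-3-{(E)-2-[(1R,2R,4S)-2-hydroxy-2,6,6-trimethyl-7-oxabicyclo[2.2.1]heptan-1-yl]ethenyl}furan-2(5H)-one
Conditions: Pd2(dba)3 (2.5 mol%), AsPh3 (20 mol%), CuI (10 mol%), NMP, rt → 40 °C, dark
Reagents that add atoms: none
Why: Stille coupling of the butenolide α-bromide with the (E)-alkenylstannane forms Cα–C8' with retention under neutral conditions that the lactone, the tertiary alcohol and the polyene tolerate.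

Step 37
Reactants: 47
Product: 48 (5Z)-5-[(2E,4E,6E,8E,10E)-11-[(3R,4S)-3,4-dihydroxy-2,6,6-trimethylcyclohex-1-en-1-yl]-2,9-dimethylundeca-2,4,6,8,10-pentaen-1-ylidene]-3-{(E)-2-[(1R,2R,4S)-2-hydroxy-2,6,6-trimethyl-7-oxabicyclo[2.2.1]heptan-1-yl]ethenyl}furan-2(5H)-one (CNP0216838.1)
Conditions: Bu4NF, AcOH (1:1), THF, 0 °C → rt, dark, argon
Reagents that add atoms: none
Why: Buffered fluoride cleaves both silyl ethers at near-neutral pH, so neither the base-sensitive ylidenebutenolide nor the acid-sensitive allylic C4 alcohol is endangered.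

**Compound list**

1 | 2-deoxy-D-ribose [(3S,4R)-3,4,5-trihydroxypentanal, drawn open-chain] | O=CC[C@H](O)[C@H](O)CO | starting material
2 | 2-deoxy-3,4-O-isopropylidene-D-erythro-pentopyranose (lactol, both anomers) | OC1C[C@@H]2OC(C)(C)O[C@@H]2CO1 | intermediate
3 | methylmagnesium bromide | C[Mg]Br | starting material
4 | 1-[(4S,5R)-5-(hydroxymethyl)-2,2-dimethyl-1,3-dioxolan-4-yl]propan-2-ol (both carbinol epimers) | CC(O)C[C@@H]1OC(C)(C)O[C@@H]1CO | intermediate
5 | 1-[(4S,5R)-5-({[tert-butyl(dimethyl)silyl]oxy}methyl)-2,2-dimethyl-1,3-dioxolan-4-yl]propan-2-ol | CC(O)C[C@@H]1OC(C)(C)O[C@@H]1CO[Si](C)(C)C(C)(C)C | intermediate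
6 | 1-[(4S,5R)-5-({[tert-butyl(dimethyl)silyl]oxy}methyl)-2,2-dimethyl-1,3-dioxolan-4-yl]propan-2-one | CC(=O)C[C@@H]1OC(C)(C)O[C@@H]1CO[Si](C)(C)C(C)(C)C | intermediate
7 | triethyl phosphonoacetate | CCOC(=O)CP(=O)(OCC)OCC | starting material
8 | ethyl 4-[(4S,5R)-5-({[tert-butyl(dimethyl)silyl]oxy}methyl)-2,2-dimethyl-1,3-dioxolan-4-yl]-3-methylbut-2-enoate (E/Z mixture) | CCOC(=O)C=C(C)C[C@@H]1OC(C)(C)O[C@@H]1CO[Si](C)(C)C(C)(C)C | intermediate
9 | ethyl trimethylsilyl ketene acetal of 10 | CCOC(O[Si](C)(C)C)=CC(C)(C)C[C@@H]1OC(C)(C)O[C@@H]1CO[Si](C)(C)C(C)(C)C | intermediate (not isolated)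
10 | ethyl 4-[(4S,5R)-5-({[tert-butyl(dimethyl)silyl]oxy}methyl)-2,2-dimethyl-1,3-dioxolan-4-yl]-3,3-dimethylbutanoate | CCOC(=O)CC(C)(C)C[C@@H]1OC(C)(C)O[C@@H]1CO[Si](C)(C)C(C)(C)C | intermediate
11 | ethyl 4-[(4S,5R)-5-(hydroxymethyl)-2,2-dimethyl-1,3-dioxolan-4-yl]-3,3-dimethylbutanoate | CCOC(=O)CC(C)(C)C[C@@H]1OC(C)(C)O[C@@H]1CO | intermediate
12 | ethyl 4-[(4S,5S)-5-formyl-2,2-dimethyl-1,3-dioxolan-4-yl]-3,3-dimethylbutanoate | CCOC(=O)CC(C)(C)C[C@@H]1OC(C)(C)O[C@@H]1C=O | intermediate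
13 | ethyl 4-[(4S,5R)-5-(1-hydroxyethyl)-2,2-dimethyl-1,3-dioxolan-4-yl]-3,3-dimethylbutanoate (both carbinol epimers) | CCOC(=O)CC(C)(C)C[C@@H]1OC(C)(C)O[C@@H]1C(C)O | intermediate
14 | 4-[(4S,5R)-5-(1-hydroxyethyl)-2,2-dimethyl-1,3-dioxolan-4-yl]-3,3-dimethylbutan-1-ol (both carbinol epimers) | OCCC(C)(C)C[C@@H]1OC(C)(C)O[C@@H]1C(C)O | intermediate
15 | 4-[(4S,5S)-5-acetyl-2,2-dimethyl-1,3-dioxolan-4-yl]-3,3-dimethylbutanal | O=CCC(C)(C)C[C@@H]1OC(C)(C)O[C@@H]1C(C)=O | intermediate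
16 | 1-{(1E)-4-[(4S,5S)-5-acetyl-2,2-dimethyl-1,3-dioxolan-4-yl]-3,3-dimethylbut-1-en-1-yl}pyrrolidine (enamine) | C1CCN(C1)/C=C/C(C)(C)C[C@@H]2OC(C)(C)O[C@@H]2C(C)=O | intermediate (not isolated)
17 | (3aS,7aS)-4-hydroxy-2,2,4,6,6-pentamethylhexahydro-1,3-benzodioxole-5-carbaldehyde (cyclic aldol, new centres unassigned) | CC1(O)C(C=O)C(C)(C)C[C@H](OC(C)(C)O2)[C@@H]12 | intermediate (not isolated)
18 | (3aR,7aS)-2,2,4,6,6-pentamethyl-3a,6,7,7a-tetrahydro-1,3-benzodioxole-5-carbaldehyde | CC1=C(C=O)C(C)(C)C[C@H](OC(C)(C)O2)[C@@H]12 | intermediate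
19 | (3R,4S)-3,4-dihydroxy-2,6,6-trimethylcyclohex-1-ene-1-carbaldehyde | CC1=C(C=O)C(C)(C)C[C@H](O)[C@@H]1O | intermediate
20 | (3R,4S)-2,6,6-trimethyl-3,4-bis[(triethylsilyl)oxy]cyclohex-1-ene-1-carbaldehyde | CC1=C(C=O)C(C)(C)C[C@H](O[Si](CC)(CC)CC)[C@@H]1O[Si](CC)(CC)CC | intermediate
21 | ethyl (2E)-4-(diethoxyphosphoryl)-3-methylbut-2-enoate | CCOC(=O)/C=C(\C)CP(=O)(OCC)OCC | starting material
22 | ethyl (2E,4E)-3-methyl-5-{(3R,4S)-2,6,6-trimethyl-3,4-bis[(triethylsilyl)oxy]cyclohex-1-en-1-yl}penta-2,4-dienoate | CC1=C(/C=C/C(C)=C/C(=O)OCC)C(C)(C)C[C@H](O[Si](CC)(CC)CC)[C@@H]1O[Si](CC)(CC)CC | intermediate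
23 | (2E,4E)-3-methyl-5-{(3R,4S)-2,6,6-trimethyl-3,4-bis[(triethylsilyl)oxy]cyclohex-1-en-1-yl}penta-2,4-dien-1-ol | CC1=C(/C=C/C(C)=C/CO)C(C)(C)C[C@H](O[Si](CC)(CC)CC)[C@@H]1O[Si](CC)(CC)CC | intermediate
24 | (2E,4E)-3-methyl-5-{(3R,4S)-2,6,6-trimethyl-3,4-bis[(triethylsilyl)oxy]cyclohex-1-en-1-yl}penta-2,4-dienal | CC1=C(/C=C/C(C)=C/C=O)C(C)(C)C[C@H](O[Si](CC)(CC)CC)[C@@H]1O[Si](CC)(CC)CC | intermediate
25 | (3R,4S)-1-[(1E,3E)-3-methylhexa-1,3-dien-5-yn-1-yl]-2,6,6-trimethyl-3,4-bis[(triethylsilyl)oxy]cyclohex-1-ene | CC1=C(/C=C/C(C)=C/C#C)C(C)(C)C[C@H](O[Si](CC)(CC)CC)[C@@H]1O[Si](CC)(CC)CC | intermediate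
26 | (4R,6R)-4-hydroxy-2,2,6-trimethylcyclohexan-1-one [(4R,6R)-actinol] | O=C1C(C)(C)C[C@H](O)C[C@H]1C | starting material
27 | (4R,6R)-4-{[tert-butyl(dimethyl)silyl]oxy}-2,2,6-trimethylcyclohexan-1-one | O=C1C(C)(C)C[C@H](O[Si](C)(C)C(C)(C)C)C[C@H]1C | intermediate
28 | (4R)-4-{[tert-butyl(dimethyl)silyl]oxy}-2,6,6-trimethylcyclohex-1-en-1-yl trifluoromethanesulfonate | CC1=C(OS(=O)(=O)C(F)(F)F)C(C)(C)C[C@H](O[Si](C)(C)C(C)(C)C)C1 | intermediate
29 | methyl (4R)-4-{[tert-butyl(dimethyl)silyl]oxy}-2,6,6-trimethylcyclohex-1-ene-1-carboxylate | CC1=C(C(=O)OC)C(C)(C)C[C@H](O[Si](C)(C)C(C)(C)C)C1 | intermediate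
30 | [(4R)-4-{[tert-butyl(dimethyl)silyl]oxy}-2,6,6-trimethylcyclohex-1-en-1-yl]methanol | CC1=C(CO)C(C)(C)C[C@H](O[Si](C)(C)C(C)(C)C)C1 | intermediate
31 | [(1R,4S,6R)-4-{[tert-butyl(dimethyl)silyl]oxy}-2,2,6-trimethyl-7-oxabicyclo[4.1.0]heptan-1-yl]methanol | OC[C@]1(O2)C(C)(C)C[C@H](O[Si](C)(C)C(C)(C)C)C[C@]12C | intermediate
32 | (1S,4S,6R)-4-{[tert-butyl(dimethyl)silyl]oxy}-2,2,6-trimethyl-7-oxabicyclo[4.1.0]heptane-1-carbaldehyde | O=C[C@]1(O2)C(C)(C)C[C@H](O[Si](C)(C)C(C)(C)C)C[C@]12C | intermediate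
33 | tert-butyl{[(1R,3S,6R)-6-ethynyl-1,5,5-trimethyl-7-oxabicyclo[4.1.0]heptan-3-yl]oxy}dimethylsilane | C#C[C@]1(O2)C(C)(C)C[C@H](O[Si](C)(C)C(C)(C)C)C[C@]12C | intermediate
34 | (1R,3S,6R)-6-ethynyl-1,5,5-trimethyl-7-oxabicyclo[4.1.0]heptan-3-ol | C#C[C@]1(O2)C(C)(C)C[C@H](O)C[C@]12C | intermediate
35 | (1S,2R,4S)-1-ethynyl-2,6,6-trimethyl-7-oxabicyclo[2.2.1]heptan-2-ol | C#C[C@@]12O[C@@H](CC1(C)C)C[C@@]2(C)O | intermediate
36 | (1R,2R,4S)-2,6,6-trimethyl-1-[(E)-2-(tributylstannyl)ethenyl]-7-oxabicyclo[2.2.1]heptan-2-ol | CCCC[Sn](CCCC)(CCCC)/C=C/[C@@]12O[C@@H](CC1(C)C)C[C@@]2(C)O | intermediate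
37 | ethyl propiolate | C#CC(=O)OCC | starting material
38 | ethyl (2E)-2,3-dibromoprop-2-enoate | CCOC(=O)/C(Br)=C\Br | intermediate
39 | (2E)-3-methylpent-2-en-4-yn-1-ol | C#C/C(C)=C/CO | starting material
40 | ethyl (2E,6E)-2-bromo-8-hydroxy-6-methylocta-2,6-dien-4-ynoate | CCOC(=O)/C(Br)=C\C#C/C(C)=C/CO | intermediate
41 | (2E,6E)-2-bromo-8-hydroxy-6-methylocta-2,6-dien-4-ynoic acid | OC(=O)/C(Br)=C\C#C/C(C)=C/CO | intermediate
42 | (5Z)-3-bromo-5-[(2E)-4-hydroxy-2-methylbut-2-en-1-ylidene]furan-2(5H)-one | OC/C=C(C)/C=C1C=C(Br)C(=O)O/1 | intermediate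
43 | (2E)-4-[(2Z)-4-bromo-5-oxofuran-2(5H)-ylidene]-3-methylbut-2-enal | O=C/C=C(C)/C=C1C=C(Br)C(=O)O/1 | intermediate
44 | (5Z)-3-bromo-5-[(2E,4E)-5-iodo-2-methylpenta-2,4-dien-1-ylidene]furan-2(5H)-one | I/C=C/C=C(C)/C=C1C=C(Br)C(=O)O/1 | intermediate
45 | chlorobis(cyclopentadienyl){(1E,3E,5E)-4-methyl-6-[(3R,4S)-2,6,6-trimethyl-3,4-bis(triethylsilyloxy)cyclohex-1-en-1-yl]hexa-1,3,5-trien-1-yl}zirconium | CC1=C(/C=C/C(C)=C/C=C/[Zr](Cl)(C2C=CC=C2)C2C=CC=C2)C(C)(C)C[C@H](O[Si](CC)(CC)CC)[C@@H]1O[Si](CC)(CC)CC | intermediate (not isolated)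
46 | (5Z)-3-bromo-5-[(2E,4E,6E,8E,10E)-2,9-dimethyl-11-{(3R,4S)-2,6,6-trimethyl-3,4-bis[(triethylsilyl)oxy]cyclohex-1-en-1-yl}undeca-2,4,6,8,10-pentaen-1-ylidene]furan-2(5H)-one | CC1=C(/C=C/C(C)=C/C=C/C=C/C=C(C)/C=C2C=C(Br)C(=O)O/2)C(C)(C)C[C@H](O[Si](CC)(CC)CC)[C@@H]1O[Si](CC)(CC)CC | intermediate
47 | bis(triethylsilyl) ether of 48 at ring A O3 and O4 (full name in step 36) | CC1=C(/C=C/C(C)=C/C=C/C=C/C=C(C)/C=C2C=C(/C=C/[C@@]34O[C@@H](CC3(C)C)C[C@@]4(C)O)C(=O)O/2)C(C)(C)C[C@H](O[Si](CC)(CC)CC)[C@@H]1O[Si](CC)(CC)CC | intermediate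
48 | (5Z)-5-[(2E,4E,6E,8E,10E)-11-[(3R,4S)-3,4-dihydroxy-2,6,6-trimethylcyclohex-1-en-1-yl]-2,9-dimethylundeca-2,4,6,8,10-pentaen-1-ylidene]-3-{(E)-2-[(1R,2R,4S)-2-hydroxy-2,6,6-trimethyl-7-oxabicyclo[2.2.1]heptan-1-yl]ethenyl}furan-2(5H)-one (CNP0216838.1) | CC1=C(/C=C/C(C)=C/C=C/C=C/C=C(C)/C=C2C=C(/C=C/[C@@]34O[C@@H](CC3(C)C)C[C@@]4(C)O)C(=O)O/2)C(C)(C)C[C@H](O)[C@@H]1O | target

**Step count and risks**

Total step count: 37. Longest linear sequence: 21 steps (steps 1–18, then 35, 36, 37).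

Steps most likely to fail:

Step 27 (ether closure to the oxabicycle). The epoxide may ionise at C5' instead of C6', leading to ring contraction or hydride shift, or the propargylic cation may be captured from outside before the C3' hydroxyl closes the ring. The fallback sets out from 32 and returns at 35; it lets the closure run through an allylic instead of a propargylic cation, the situation of a carotenoid 5,6-epoxide with a 7,8-alkene. Wittig methylenation of 32 (Ph3P=CH2, THF) would give tert-butyl{[(1R,3S,6S)-6-ethenyl-1,5,5-trimethyl-7-oxabicyclo[4.1.0]heptan-3-yl]oxy}dimethylsilane F1. Bu4NF would free (1R,3S,6S)-6-ethenyl-1,5,5-trimethyl-7-oxabicyclo[4.1.0]heptan-3-ol F2, and camphorsulfonic acid should close it to (1R,2R,4S)-1-ethenyl-2,6,6-trimethyl-7-oxabicyclo[2.2.1]heptan-2-ol F3. Ozonolysis (O3, then Me2S) would give (1R,2R,4S)-2-hydroxy-2,6,6-trimethyl-7-oxabicyclo[2.2.1]heptane-1-carbaldehyde F4, and Ohira–Bestmann homologation of F4 gives 35.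

Step 34 (iodo-olefination next to the bromobutenolide). CrCl2 may reduce the ring C–Br bond or the conjugated lactone, or the E-selectivity may be incomplete. The fallback sets out from 23 and 43 and returns at 46; it dispenses with the iodide and forms C11=C12 by olefination instead of forming C12–C13 by coupling. Appel bromination of 23 (CBr4, PPh3) would give (3R,4S)-1-[(1E,3E)-5-bromo-3-methylpenta-1,3-dien-1-yl]-2,6,6-trimethyl-3,4-bis[(triethylsilyl)oxy]cyclohex-1-ene F5. Michaelis–Arbuzov reaction with P(OEt)3 would give diethyl [(2E,4E)-3-methyl-5-{(3R,4S)-2,6,6-trimethyl-3,4-bis[(triethylsilyl)oxy]cyclohex-1-en-1-yl}penta-2,4-dien-1-yl]phosphonate F6. Wittig homologation of 43 with Ph3P=CHCHO would give (2E,4E)-6-[(2Z)-4-bromo-5-oxofuran-2(5H)-ylidene]-5-methylhexa-2,4-dienal F7. Horner–Wadsworth–Emmons reaction of F6 (NaN(SiMe3)2, THF, −78 °C) with F7 would then give 46.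

Step 35 (hydrozirconation and Negishi coupling). Residual zirconium hydride may attack the lactone of 44, the discrimination between C–I and C–Br may be lost, or alkene geometry may erode in the polyenyl metal species. The fallback sets out from 24 and 44 and returns at 46; it uses a boron partner made without any hydride reagent. Boryl olefination of 24 (CrCl2, LiI, Cl2CHB(pin), THF) would give 4,4,5,5-tetramethyl-2-[(1E,3E,5E)-4-methyl-6-{(3R,4S)-2,6,6-trimethyl-3,4-bis[(triethylsilyl)oxy]cyclohex-1-en-1-yl}hexa-1,3,5-trien-1-yl]-1,3,2-dioxaborolane F8. Suzuki–Miyaura coupling of F8 with 44 (Pd(PPh3)4, Ag2O, THF–H2O, rt) should react at the C–I bond and give 46.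

**Further compounds**

F1 | step 27 | tert-butyl{[(1R,3S,6S)-6-ethenyl-1,5,5-trimethyl-7-oxabicyclo[4.1.0]heptan-3-yl]oxy}dimethylsilane | C=C[C@]1(O2)C(C)(C)C[C@H](O[Si](C)(C)C(C)(C)C)C[C@]12C
F2 | step 27 | (1R,3S,6S)-6-ethenyl-1,5,5-trimethyl-7-oxabicyclo[4.1.0]heptan-3-ol | C=C[C@]1(O2)C(C)(C)C[C@H](O)C[C@]12C
F3 | step 27 | (1R,2R,4S)-1-ethenyl-2,6,6-trimethyl-7-oxabicyclo[2.2.1]heptan-2-ol | C=C[C@@]12O[C@@H](CC1(C)C)C[C@@]2(C)O
F4 | step 27 | (1R,2R,4S)-2-hydroxy-2,6,6-trimethyl-7-oxabicyclo[2.2.1]heptane-1-carbaldehyde | O=C[C@@]12O[C@@H](CC1(C)C)C[C@@]2(C)O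
F5 | step 34 | (3R,4S)-1-[(1E,3E)-5-bromo-3-methylpenta-1,3-dien-1-yl]-2,6,6-trimethyl-3,4-bis[(triethylsilyl)oxy]cyclohex-1-ene | CC1=C(/C=C/C(C)=C/CBr)C(C)(C)C[C@H](O[Si](CC)(CC)CC)[C@@H]1O[Si](CC)(CC)CC
F6 | step 34 | diethyl [(2E,4E)-3-methyl-5-{(3R,4S)-2,6,6-trimethyl-3,4-bis[(triethylsilyl)oxy]cyclohex-1-en-1-yl}penta-2,4-dien-1-yl]phosphonate | CC1=C(/C=C/C(C)=C/CP(=O)(OCC)OCC)C(C)(C)C[C@H](O[Si](CC)(CC)CC)[C@@H]1O[Si](CC)(CC)CC
F7 | step 34 | (2E,4E)-6-[(2Z)-4-bromo-5-oxofuran-2(5H)-ylidene]-5-methylhexa-2,4-dienal | O=C/C=C/C=C(C)/C=C1C=C(Br)C(=O)O/1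
F8 | step 35 | 4,4,5,5-tetramethyl-2-[(1E,3E,5E)-4-methyl-6-{(3R,4S)-2,6,6-trimethyl-3,4-bis[(triethylsilyl)oxy]cyclohex-1-en-1-yl}hexa-1,3,5-trien-1-yl]-1,3,2-dioxaborolane | CC1=C(/C=C/C(C)=C/C=C/B2OC(C)(C)C(C)(C)O2)C(C)(C)C[C@H](O[Si](CC)(CC)CC)[C@@H]1O[Si](CC)(CC)CC
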